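**Slow loss.** J leaves slowly, and the order of that loss is what I read first in these flasks.

| flask | J | remark | time |
|---|---|---|---|
| grey | 0.025 M | run made earlier |  |
| blue | 0.19 M | run made earlier |  |
| east | 0.072 M |  | 5.0 min |
| north | 0.15 M |  | 5.0 min |
| south | 0.050 M |  | 5.0 min |
| west | 0.020 M |  | 5.0 min |

- grey (time / min: Q / %, J / %): 0.333: 0.6, 88.7; 0.833: 2.8, 73.1; 1.50: 5.9, 52.4; 2.50: 11.2, 23.2
- blue (time / min: Q / %, J / %): 0.333: 0.6, 98.8; 0.833: 0.6, 96.1; 1.50: 0.6, 93.5; 2.50: 1.3, 89.8

(standard deviation of a reading: 0.3 percentage points)

- J is a solid; its amount is given per volume of the solution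
- the earlier runs were read with a standard deviation of 0.3 percentage points
- at the start none of J is in solution
- what has only dissolved of J counts as not reacted
- a reading or a percentage of Q counts all its forms, free or not

1. all flasks from highest to lowest amount of Q, in percent of the J charged, at 5.0 min (east / north / south / west)
2. the amount of Q, in percent of the J charged of the flask you put first, at 5.0 min
3. the amount of Q, in percent of the J charged of the flask you put last, at 5.0 min

**The pace.** Up to 2.50 min the readings show the grey run losing J at 0.00768 M min⁻¹ and the blue run at 0.00775 M min⁻¹, about the same, though blue holds 7.60 times the charge. I call this the dissolving pace: moles of J leaving the J reading per litre per minute. Read from these two runs, it is zero order in J while solid stands. Q per litre also agrees at 2.50 min, with 0.00280 M in grey and 0.00247 M in blue.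

**The ledger.** My own books for J, the limiting reagent, run per litre. By 5.0 min the pace draws 0.0384 M, so on this estimate south keeps solid, as do east and north, while west closes its solid account at about 2.60 min. Between the last two grey readings, Q gains 0.00132 M min⁻¹, a share of 17.3 % of the pace as read. Carried forward, that enters 0.00611 M of Q in my books, and the other 0.0323 M stands under unread forms. Dividing by the charges gives south 12.2 %, east 8.49 % and north 4.08 %. West, at the same share of its charge, gets 17.3 %, which puts it ahead of south.

**The forecast.** It gives west > south > east > north, with 19 % first and 3.9 % last, on this ground: “It is zero order while solid remains, which suggests a saturated solution.” My order is the same; my west figure is lower than its 19 %, and my north figure is higher than its 3.9 %.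

**The flask.** It gives west > south > east > north: west 19.3 %, south 12.6 %, east 8.74 %, north 4.19 %.

    X ⇌ Q (K = 0.820, k = 0.0160 s⁻¹)
    Q ⇌ D (K = 1.00, k = 0.0750 s⁻¹)
    D ⇌ L (K = 0.710, k = 9.40 × 10⁻⁴ s⁻¹)
    X ⇌ G (K = 1.40, k = 0.0660 s⁻¹)
    X + Q ⇌ E, settled at all times (K = 10.0 M⁻¹)
    J ⇌ X, rate k6*(cs6 - [X]) while solid is left; crystals form when [X] > cs6 (solubility = 35.0 mM, k = 0.00410 s⁻¹)

**Pace again.** The pace leaves north 74.4 % of its J at 5.00 min, and that flask shows 76.1 %. The neighbouring flask is west stopped at 2.0 min. There the same pace draws 0.0154 M from a charge of 0.020 M, which leaves 23.2 % as J. That flask holds 21.6 % as J and a further 26.2 % as X, the dissolved form, so 48 % of the charge is still there, solid or dissolved, and its Q, all forms counted, stands at 10.6 %.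

The readings are simulated for an exercise, noise included.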